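## Retrosynthetic overview

1. Numbering: ring B (cyclohexane) has C1 = CH bonded to ring A, C3 = CMe2, C4 = CHBr, C5 and C6 = the two adjacent CH2. Ring A (7-oxabicyclo[2.2.1]heptane) has C1' = C–CH3, C2' = CHBr, C4' = bridgehead bonded to C1, O7' = bridge.
2. Target 21 ⇒ open-chain boronate 19. Ring B is closed last through the C5–C6 bond: a C6 radical (from C6–Bpin) adds 6-endo to C5 of a C4(Br)=C5H2 alkene, and hydrogen transfer then sets C4.
3. 19 ⇒ alkyne 17 ⇒ 15. The O7' bridge of ring A comes from bromoetherification (sets C1' and C2' from C4'); C1 comes from ligand-controlled CuH hydroboration of 13.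
4. 13 ⇒ achiral ketone 10 (chiral lithium amide desymmetrisation sets C4') ⇒ vinyllithium 8 + ketone 7. The chain comes from isobutyraldehyde 1, 2,3-dibromopropene 2 and a one-carbon homologation.
5. Enabling feature: C4 bears Br and is flanked by the quaternary C3, so the C4(Br)=C5H2 unit exposes only C5 to the C6 radical, and the axial C3 methyl steers hydrogen to C4. Ring order: ring A carbocycle (bought), O7' bridge (step 8), ring B (step 11).

Key step: step 11

Remark 1: the (S,S)-amide in step 5 is assumed to give the (4S)-enolate, by analogy with 4-tert-butylcyclohexanone and with the alkenyl group equatorial; if the sense is reversed, the (R,R)-amide is used.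
Remark 2: DTBM-SEGPHOS in step 7 is used as whichever ligand antipode gives (S) at C1.

## Route

Step 1
Reactants: 1 isobutyraldehyde; 2 2,3-dibromoprop-1-ene
Product: 3 4-bromo-2,2-dimethylpent-4-enal
Conditions: 50% aq. NaOH, Bu4NI (cat.), toluene, 60 °C
Reagents that add atoms: none
Why: Phase-transfer C-alkylation of an aldehyde with a single α-hydrogen (SN2 at the allylic CH2Br, vinylic bromide inert) builds the quaternary C3 of ring B without aldol condensation.

Step 2
Reactants: 3 4-bromo-2,2-dimethylpent-4-enal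
Product: 4 5-bromo-3,3-dimethylhex-5-en-1-yne
Conditions: dimethyl (1-diazo-2-oxopropyl)phosphonate, K2CO3, MeOH, 0 °C → rt
Reagents that add atoms: dimethyl (1-diazo-2-oxopropyl)phosphonate, COP(=O)(OC)C(=[N+]=[N-])C(C)=O
Why: Seyferth–Gilbert homologation of the non-enolisable aldehyde adds the carbon that becomes C5, under mild base that leaves the 2-bromoalkene untouched.

Step 3
Reactants: 4 5-bromo-3,3-dimethylhex-5-en-1-yne
Product: 6 (5-bromo-3,3-dimethylhex-5-en-1-yn-1-yl)trimethylsilane, via lithium acetylide 5 (not isolated)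
Conditions: LiHMDS, THF, −78 °C; Me3SiCl, −78 °C → rt
Reagents that add atoms: chlorotrimethylsilane, C[Si](C)(C)Cl
Why: Deprotonation of the only acidic C–H and C-silylation masks the alkyne for the organolithium and copper hydride steps.

Step 4
Reactants: 6 (5-bromo-3,3-dimethylhex-5-en-1-yn-1-yl)trimethylsilane; 7 4,4-dimethoxycyclohexan-1-one
Product: 10 4-hydroxy-4-[4,4-dimethyl-6-(trimethylsilyl)hex-1-en-5-yn-2-yl]cyclohexan-1-one, via vinyllithium 8 (not isolated), via lithium alkoxide 9 (not isolated)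
Conditions: t-BuLi (2 equiv), Et2O, −78 °C; 7, −78 °C; then 1 M aq. HCl, THF, 0 °C
Reagents that add atoms: water, O
Why: Bromine–lithium exchange gives the 1,1-disubstituted vinyllithium, whose 1,2-addition to the ketone forms the C1–C4' bond, and the dimethyl ketal is hydrolysed in the mildly acidic work-up; 10 is achiral.

Step 5
Reactants: 10 4-hydroxy-4-[4,4-dimethyl-6-(trimethylsilyl)hex-1-en-5-yn-2-yl]cyclohexan-1-one
Product: 12 (4S)-4-hydroxy-4-[4,4-dimethyl-6-(trimethylsilyl)hex-1-en-5-yn-2-yl]cyclohex-1-en-1-yl trifluoromethanesulfonate, via dilithium enolate 11 (not isolated)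
Conditions: (S,S)-bis(1-phenylethyl)amine, n-BuLi, LiCl, THF, −78 °C (2.2 equiv of amide); then N-(5-chloropyridin-2-yl)-1,1,1-trifluoro-N-(trifluoromethylsulfonyl)methanesulfonamide, −78 → −20 °C
Reagents that add atoms: N-(5-chloropyridin-2-yl)-1,1,1-trifluoro-N-(trifluoromethylsulfonyl)methanesulfonamide, FC(F)(F)S(=O)(=O)N(c1ccc(Cl)cn1)S(=O)(=O)C(F)(F)F
Why: Enantioselective deprotonation of a 4,4-disubstituted cyclohexanone by a C2-symmetric chiral lithium amide (the first equivalent forms the alkoxide) removes one of the two enantiotopic axial α-protons in the chair with the alkenyl group equatorial, which fixes the arm that carries the double bond and makes C4' a stereocentre (S); O-triflation traps the enolate regiospecifically.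

Step 6
Reactants: 12 (4S)-4-hydroxy-4-[4,4-dimethyl-6-(trimethylsilyl)hex-1-en-5-yn-2-yl]cyclohex-1-en-1-yl trifluoromethanesulfonate
Product: 13 (1S)-1-[4,4-dimethyl-6-(trimethylsilyl)hex-1-en-5-yn-2-yl]-4-methylcyclohex-3-en-1-ol
Conditions: MeMgBr (3.5 equiv), Fe(acac)3 (cat.), THF/NMP, −30 → 0 °C
Reagents that add atoms: methylmagnesium bromide, C[Mg]Br
Why: Iron-catalysed Kumada-type cross-coupling of the enol triflate installs the C1' methyl group without moving the double bond; the excess Grignard reagent covers the free hydroxyl.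

Step 7
Reactants: 13 (1S)-1-[4,4-dimethyl-6-(trimethylsilyl)hex-1-en-5-yn-2-yl]-4-methylcyclohex-3-en-1-ol
Product: 15 (1S)-1-[(2S)-4,4-dimethyl-1-(4,4,5,5-tetramethyl-1,3,2-dioxaborolan-2-yl)-6-(trimethylsilyl)hex-5-yn-2-yl]-4-methylcyclohex-3-en-1-ol, via O-boryl ether 14 (not isolated)
Conditions: Cu(OAc)2 (cat.), DTBM-SEGPHOS (cat.; one antipode, chosen to give 15), pinacolborane (2.5 equiv), THF, 40 °C; aq. NH4Cl work-up
Reagents that add atoms: pinacolborane, CC1(C)OBOC1(C)C
Why: Copper hydride-catalysed anti-Markovnikov hydroboration of the 1,1-disubstituted alkene delivers hydride to C1 on the face chosen by the bisphosphine, which distinguishes the fully substituted C4' from the CH2 group (catalyst control, no bias from the remote and locally symmetric C4'), while the trisubstituted ring alkene and the hindered silylalkyne stay inert.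

Step 8
Reactants: 15 (1S)-1-[(2S)-4,4-dimethyl-1-(4,4,5,5-tetramethyl-1,3,2-dioxaborolan-2-yl)-6-(trimethylsilyl)hex-5-yn-2-yl]-4-methylcyclohex-3-en-1-ol
Product: 16 2-{(2S)-2-[(1S,3R,4R)-3-bromo-4-methyl-7-oxabicyclo[2.2.1]heptan-1-yl]-4,4-dimethyl-6-(trimethylsilyl)hex-5-yn-1-yl}-4,4,5,5-tetramethyl-1,3,2-dioxaborolane
Conditions: N-bromosuccinimide, CH2Cl2, −20 → 0 °C
Reagents that add atoms: N-bromosuccinimide, O=C1CCC(=O)N1Br
Why: Bromoetherification: the bromonium ion on the alkene face anti to the hydroxyl is opened at the tertiary C1' by the C4' oxygen (Markovnikov, anti addition), which closes the O7' bridge and sets C1' (R) and the endo bromide at C2' (R) from C4' alone.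

Step 9
Reactants: 16 2-{(2S)-2-[(1S,3R,4R)-3-bromo-4-methyl-7-oxabicyclo[2.2.1]heptan-1-yl]-4,4-dimethyl-6-(trimethylsilyl)hex-5-yn-1-yl}-4,4,5,5-tetramethyl-1,3,2-dioxaborolane
Product: 17 2-{(2S)-2-[(1S,3R,4R)-3-bromo-4-methyl-7-oxabicyclo[2.2.1]heptan-1-yl]-4,4-dimethylhex-5-yn-1-yl}-4,4,5,5-tetramethyl-1,3,2-dioxaborolane
Conditions: K2CO3 (cat.), MeOH, rt
Reagents that add atoms: none
Why: Base-catalysed methanolysis of the C(sp)–Si bond frees the terminal alkyne; the alkyl pinacol boronate, the ether and the alkyl bromide are stable.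

Step 10
Reactants: 17 2-{(2S)-2-[(1S,3R,4R)-3-bromo-4-methyl-7-oxabicyclo[2.2.1]heptan-1-yl]-4,4-dimethylhex-5-yn-1-yl}-4,4,5,5-tetramethyl-1,3,2-dioxaborolane
Product: 19 2-{(2S)-5-bromo-2-[(1S,3R,4R)-3-bromo-4-methyl-7-oxabicyclo[2.2.1]heptan-1-yl]-4,4-dimethylhex-5-en-1-yl}-4,4,5,5-tetramethyl-1,3,2-dioxaborolane, via alkenylborane 18 (not isolated)
Conditions: B-bromo-9-borabicyclo[3.3.1]nonane, CH2Cl2, 0 °C; then AcOH, 0 °C → rt
Reagents that add atoms: B-bromo-9-borabicyclo[3.3.1]nonane, BrB1C2CCCC1CCC2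
Why: Bromoboration adds B–Br syn across the terminal alkyne with bromine on the internal carbon (C4), and protonolysis of the alkenyl–boron bond gives the 2-bromo-1-alkene (net Markovnikov HBr addition) without strong protic acid.

Step 11
Reactants: 19 2-{(2S)-5-bromo-2-[(1S,3R,4R)-3-bromo-4-methyl-7-oxabicyclo[2.2.1]heptan-1-yl]-4,4-dimethylhex-5-en-1-yl}-4,4,5,5-tetramethyl-1,3,2-dioxaborolane
Product: 21 (1R,2R,4S)-2-bromo-4-[(1S,4S)-4-bromo-3,3-dimethylcyclohexyl]-1-methyl-7-oxabicyclo[2.2.1]heptane, via lithium boronate complex 20 (not isolated)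
Conditions: PhLi (1 equiv), THF, −78 → 0 °C; then [Ir(dF(CF3)ppy)2(dtbbpy)]PF6 (cat.), i-Pr3SiSH (cat.), MeOH/MeCN, blue LEDs, rt, high dilution
Reagents that add atoms: none
Why: Proposed new method: single-electron oxidation of the phenyl boronate complex 20 by the excited trivalent iridium photocatalyst releases the primary C6 radical (and PhBpin), which adds to C5, the unsubstituted terminus of the C4(Br)=C5H2 alkene, and the resulting α-bromo C4 radical is quenched by hydrogen transfer from the thiol, the thiyl radical being returned to thiol by the reduced photocatalyst and methanol. The closest known reactions are the photoredox protodeboronation of alkyl pinacol boronate complexes and the 6-endo cyclisation of 5-substituted hex-5-enyl radicals; their combination on a 2-bromoalkene with retention of the C–Br bond is new. Ring B closes in the 6-endo-trig mode, because the 5-exo alternative would need attack at the fully substituted C4, which carries bromine and is shielded by the quaternary C3. The new stereocentre C4 is controlled by the ring: in the chair that keeps ring A equatorial at C1, hydrogen is delivered axially to C4, anti to the axial C3 methyl group, so bromine ends equatorial and trans to C1 (4S). The step needs cyclisation to outrun direct hydrogen transfer to the C6 radical, which catalytic thiol at high dilution and the gem-dimethyl group on the chain should secure. It also needs both C–Br bonds to survive, which the absence of tin or silyl radicals and the mild reducing power of the catalyst should secure.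

## Compound list

1 | isobutyraldehyde (2-methylpropanal) | CC(C)C=O | starting material
2 | 2,3-dibromoprop-1-ene | C=C(Br)CBr | starting material
3 | 4-bromo-2,2-dimethylpent-4-enal | O=CC(C)(C)CC(Br)=C | intermediate
4 | 5-bromo-3,3-dimethylhex-5-en-1-yne | C#CC(C)(C)CC(Br)=C | intermediate
5 | (5-bromo-3,3-dimethylhex-5-en-1-yn-1-yl)lithium | [Li]C#CC(C)(C)CC(Br)=C | intermediate
6 | (5-bromo-3,3-dimethylhex-5-en-1-yn-1-yl)trimethylsilane | C[Si](C)(C)C#CC(C)(C)CC(Br)=C | intermediate
7 | 4,4-dimethoxycyclohexan-1-one | COC1(OC)CCC(=O)CC1 | starting material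
8 | [4,4-dimethyl-6-(trimethylsilyl)hex-1-en-5-yn-2-yl]lithium | [Li]C(=C)CC(C)(C)C#C[Si](C)(C)C | intermediate
9 | lithium 4,4-dimethoxy-1-[4,4-dimethyl-6-(trimethylsilyl)hex-1-en-5-yn-2-yl]cyclohexan-1-olate | [Li]OC1(CCC(OC)(OC)CC1)C(=C)CC(C)(C)C#C[Si](C)(C)C | intermediate
10 | 4-hydroxy-4-[4,4-dimethyl-6-(trimethylsilyl)hex-1-en-5-yn-2-yl]cyclohexan-1-one | O=C1CCC(O)(CC1)C(=C)CC(C)(C)C#C[Si](C)(C)C | intermediate
11 | dilithium (S)-enolate alkoxide of 10 | C=C(CC(C)(C)C#C[Si](C)(C)C)[C@@]1(O[Li])CC=C(O[Li])CC1 | intermediate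
12 | (4S)-4-hydroxy-4-[4,4-dimethyl-6-(trimethylsilyl)hex-1-en-5-yn-2-yl]cyclohex-1-en-1-yl trifluoromethanesulfonate | C=C(CC(C)(C)C#C[Si](C)(C)C)[C@@]1(O)CC=C(OS(=O)(=O)C(F)(F)F)CC1 | intermediate
13 | (1S)-1-[4,4-dimethyl-6-(trimethylsilyl)hex-1-en-5-yn-2-yl]-4-methylcyclohex-3-en-1-ol | C=C(CC(C)(C)C#C[Si](C)(C)C)[C@@]1(O)CC=C(C)CC1 | intermediate
14 | O-pinacolboryl ether of 15 | C[Si](C)(C)C#CC(C)(C)C[C@@H]([C@@]1(OB2OC(C)(C)C(C)(C)O2)CC=C(C)CC1)CB3OC(C)(C)C(C)(C)O3 | intermediate
15 | (1S)-1-[(2S)-4,4-dimethyl-1-(4,4,5,5-tetramethyl-1,3,2-dioxaborolan-2-yl)-6-(trimethylsilyl)hex-5-yn-2-yl]-4-methylcyclohex-3-en-1-ol | C[Si](C)(C)C#CC(C)(C)C[C@@H]([C@@]1(O)CC=C(C)CC1)CB2OC(C)(C)C(C)(C)O2 | intermediate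
16 | 2-{(2S)-2-[(1S,3R,4R)-3-bromo-4-methyl-7-oxabicyclo[2.2.1]heptan-1-yl]-4,4-dimethyl-6-(trimethylsilyl)hex-5-yn-1-yl}-4,4,5,5-tetramethyl-1,3,2-dioxaborolane | C[Si](C)(C)C#CC(C)(C)C[C@@H]([C@@]12CC[C@@](C)(O1)[C@H](Br)C2)CB3OC(C)(C)C(C)(C)O3 | intermediate
17 | 2-{(2S)-2-[(1S,3R,4R)-3-bromo-4-methyl-7-oxabicyclo[2.2.1]heptan-1-yl]-4,4-dimethylhex-5-yn-1-yl}-4,4,5,5-tetramethyl-1,3,2-dioxaborolane | C#CC(C)(C)C[C@@H]([C@@]12CC[C@@](C)(O1)[C@H](Br)C2)CB3OC(C)(C)C(C)(C)O3 | intermediate
18 | (Z)-2-bromoalkenyl-9-borabicyclo[3.3.1]nonane adduct of 17 | Br/C(=C\B1C2CCCC1CCC2)C(C)(C)C[C@@H]([C@@]34CC[C@@](C)(O3)[C@H](Br)C4)CB5OC(C)(C)C(C)(C)O5 | intermediate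
19 | 2-{(2S)-5-bromo-2-[(1S,3R,4R)-3-bromo-4-methyl-7-oxabicyclo[2.2.1]heptan-1-yl]-4,4-dimethylhex-5-en-1-yl}-4,4,5,5-tetramethyl-1,3,2-dioxaborolane | C=C(Br)C(C)(C)C[C@@H]([C@@]12CC[C@@](C)(O1)[C@H](Br)C2)CB3OC(C)(C)C(C)(C)O3 | intermediate
20 | lithium phenyl boronate complex of 19 | [Li+].C=C(Br)C(C)(C)C[C@@H]([C@@]12CC[C@@](C)(O1)[C@H](Br)C2)C[B-]3(c4ccccc4)OC(C)(C)C(C)(C)O3 | intermediate
21 | (1R,2R,4S)-2-bromo-4-[(1S,4S)-4-bromo-3,3-dimethylcyclohexyl]-1-methyl-7-oxabicyclo[2.2.1]heptane | CC1(C)C[C@@H]([C@@]23CC[C@@](C)(O2)[C@H](Br)C3)CC[C@@H]1Br | target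

## Step count and risks

Total step count: 11. Longest linear sequence: 11 steps (1 → 21); ketone 7 is bought.

Steps most likely to fail:

1. Step 11 (Proposed new method). The C6 radical may take hydrogen before it cyclises (plain protodeboronation), close 5-exo at C4 with loss of a bromine atom, or receive hydrogen at C4 with poor axial selectivity. The fallback sets out from 17 and returns at 21. Anti addition of iodine monobromide to the alkyne of 17 (IBr, CH2Cl2, −78 °C; iodine on the terminal carbon, bromine on C4) would give the (E)-2-bromo-1-iodoalkene F1. An intramolecular B-alkyl Suzuki–Miyaura coupling (Pd(dppf)Cl2, Cs2CO3, DMF/H2O) would join C6 to C5 at the more reactive C–I bond and give the ring B alkenyl bromide F2. A Mukaiyama-type hydrogen atom transfer hydrogenation (Mn(dpm)3 cat., PhSiH3, t-BuOOH, i-PrOH), which reduces haloalkenes without loss of halogen and delivers hydrogen axially, would then give 21.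

2. Step 7. Hydrocupration of the hindered 1,1-disubstituted alkene may be slow, or facial discrimination may be insufficient, which would give C1 epimers that are hard to separate. The fallback sets out from 13 and returns at 15. Reagent-controlled hydroboration with a stoichiometric chiral dialkylborane, 10-(trimethylsilyl)-9-borabicyclo[3.3.2]decane (a class that works best when the alkene carries one fully substituted and one primary substituent), followed by NaOH/H2O2 would give diol F3. Appel iodination of the primary hydroxyl (I2, PPh3, imidazole) would give iodide F4, and copper-catalysed borylation (B2pin2, CuI, PPh3, LiOMe, DMF) would return to 15.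

3. Step 5. Discrimination of the enantiotopic α-protons may be incomplete, because the alkoxide and the alkenyl group differ too little in size to hold one chair, or proton exchange may occur before triflation. The fallback sets out from 6 and returns at 12. Vinyllithium 8 (made from 6 as in step 4) would be added to 4,4-dimethoxycyclohexa-2,5-dien-1-one F5 to give carbinol F6 (not isolated), whose ketal is cleaved on mild acid work-up to the flat 4-hydroxycyclohexa-2,5-dienone F7. A copper hydride-catalysed asymmetric conjugate reduction (Cu(OAc)2, chiral bisphosphine, silane) would reduce one of the two enantiotopic enone double bonds, which lie next to the differentiating OH/alkenyl pair, and give enone F8. Conjugate reduction of the remaining enone with lithium tri-sec-butylborohydride and O-triflation of the regiodefined enolate with the triflimide of step 5 would give 12.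

## Further compounds

F1 | step 11 | 2-{(2S,5E)-5-bromo-2-[(1S,3R,4R)-3-bromo-4-methyl-7-oxabicyclo[2.2.1]heptan-1-yl]-6-iodo-4,4-dimethylhex-5-en-1-yl}-4,4,5,5-tetramethyl-1,3,2-dioxaborolane | I/C=C(/Br)C(C)(C)C[C@@H]([C@@]12CC[C@@](C)(O1)[C@H](Br)C2)CB3OC(C)(C)C(C)(C)O3
F2 | step 11 | (1R,2R,4S)-2-bromo-4-[(1S)-4-bromo-5,5-dimethylcyclohex-3-en-1-yl]-1-methyl-7-oxabicyclo[2.2.1]heptane | BrC1=CC[C@H]([C@@]23CC[C@@](C)(O2)[C@H](Br)C3)CC1(C)C
F3 | step 7 | (2R)-2-[(1S)-1-hydroxy-4-methylcyclohex-3-en-1-yl]-4,4-dimethyl-6-(trimethylsilyl)hex-5-yn-1-ol | C[Si](C)(C)C#CC(C)(C)C[C@@H]([C@@]1(O)CC=C(C)CC1)CO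
F4 | step 7 | (1S)-1-[(2S)-1-iodo-4,4-dimethyl-6-(trimethylsilyl)hex-5-yn-2-yl]-4-methylcyclohex-3-en-1-ol | C[Si](C)(C)C#CC(C)(C)C[C@@H]([C@@]1(O)CC=C(C)CC1)CI
F5 | step 5 | 4,4-dimethoxycyclohexa-2,5-dien-1-one (bought) | COC1(OC)C=CC(=O)C=C1
F6 | step 5 | 4,4-dimethoxy-1-[4,4-dimethyl-6-(trimethylsilyl)hex-1-en-5-yn-2-yl]cyclohexa-2,5-dien-1-ol | COC1(OC)C=CC(O)(C=C1)C(=C)CC(C)(C)C#C[Si](C)(C)C
F7 | step 5 | 4-hydroxy-4-[4,4-dimethyl-6-(trimethylsilyl)hex-1-en-5-yn-2-yl]cyclohexa-2,5-dien-1-one | O=C1C=CC(O)(C=C1)C(=C)CC(C)(C)C#C[Si](C)(C)C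
F8 | step 5 | (4S)-4-hydroxy-4-[4,4-dimethyl-6-(trimethylsilyl)hex-1-en-5-yn-2-yl]cyclohex-2-en-1-one | C=C(CC(C)(C)C#C[Si](C)(C)C)[C@@]1(O)C=CC(=O)CC1
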